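(The readings are calculated with constants of no real substance, and the scatter is random.)

A level cannot stand at a peak with nothing leaving it, so the north-west run has a leak, and I can size it. Substrate plus single product falls by 25 percentage points between 4.00 min and 15.0 min, while single product stands near 42.1 %. Level over outflow is a time constant: 18.2 min at 50 °C. I call it the lifetime of single product: the level divided by the rate at which it leaks away.

| flask | substrate | coupling partner | temperature | remark | time |
|---|---|---|---|---|---|
| south | 13 mM | 30 mM | 0 °C | run made earlier |  |
| north-west | 30 mM | 30 mM | 50 °C | run made earlier |  |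
| noon | 20 mM | 30.0 mM | 5 °C |  | 2.5 h |
| spring | 20 mM | 30.0 mM | 95 °C |  | 2.5 h |
| dawn | 20 mM | 30.0 mM | 35 °C |  | 2.5 h |
| midnight | 20 mM | 30.0 mM | 65 °C |  | 2.5 h |

south run (percent of the substrate charged)

| time / h | single product / % | substrate / % |
|---|---|---|
| 0.333 | 4.5 | 95.7 |
| 0.833 | 10.4 | 89.8 |
| 1.50 | 18.1 | 81.6 |
| 2.50 | 27.7 | 71.9 |

north-west run (percent of the substrate charged)

| time / min | single product / % | substrate / % |
|---|---|---|
| 4.00 | 37.9 | 58.3 |
| 8.00 | 44.2 | 42.4 |
| 12.0 | 42.1 | 33.8 |
| 15.0 | 40.3 | 30.4 |

(each reading ± 0.3 percentage points)



1. which flask leads in amount of single product, in percent of the substrate charged ("all alike" within 1.5 percentage points) (noon / spring / dawn / midnight / all alike)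
2. how much single product is there at the end, in percent of the substrate charged: noon
3. how much single product is there at the end, in percent of the substrate charged: spring
4. how much single product is there at the end, in percent of the substrate charged: dawn
5. how much single product is there at the end, in percent of the substrate charged: midnight

Here is my note for the bench. The south run still accounts for 99.6 % of the charge at 2.50 h, so no leak shows at 0 °C. Noon, at 5 °C, stands close to that temperature, so I expect it clean too. Single product in the south run is still climbing at its last reading, 27.7 %, so don't stop noon early. Midnight at 65 °C and spring at 95 °C are hotter than the run that leaked, and I assume warming shortens the lifetime. Then 2.5 h is at least 8.26 lifetimes, and a level cut off from its feed at the start shrinks to 0.0259 % of itself. I expect single product close to zero in both when you come.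

The forecast puts noon first with 40 % (36 % to 44 %), then dawn 30 %, midnight 22 % and spring 15 %: “product is then eaten until partner runs out”. I part from it on the hot two.

The flasks give noon 38.1 %, dawn 28.8 %, midnight 0 % and spring 0 %.

    single product → over-reaction product (k = 0.00680 min⁻¹, Ea = 102 kJ mol⁻¹)
    single product + by-product → side product (k = 0.190 L mol⁻¹ min⁻¹, Ea = 52.0 kJ mol⁻¹)
    coupling partner → decomposed reagent (k = 0.00340 min⁻¹, Ea = 106 kJ mol⁻¹)
    coupling partner + single product → bis adduct + by-product (k = 0.0320 L mol⁻¹ min⁻¹, Ea = 57.0 kJ mol⁻¹)
    substrate + coupling partner → single product + by-product (k = 2.00 L mol⁻¹ min⁻¹, Ea = 65.0 kJ mol⁻¹)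
    (constants at 35 °C)

Midnight ends with 0 % single product and 78.6 % over-reaction product. Coupling partner, the limiting reagent there, stands at 0 % of its charge, so the feed has stopped with 15.7 % substrate unused. In spring, striking out the conversion of single product into over-reaction product lifts the end value to 5.53 %, the largest single effect. Dawn, read the same way between 1.25 h and 2.50 h, gives a lifetime of 1.68 h, and 28.8 % single product stands at its end.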